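(The constants are assumed; the rest is arithmetic.)

I began from the time of reading, for Z is made and then lost, and a count of it holds for one moment.

    Z → L (k1 = 3.26 × 10⁻⁴ s⁻¹)
    L + J → L.J (k2 = 0.0652 M⁻¹ s⁻¹)
    D + X → Z + J (k3 = 0.00828 M⁻¹ s⁻¹)

common to all: X 0.109 M
- violet: D 0.091 M (fed, over 2.50 h); time 2.5 h; all but D at the start; D goes in evenly over 2.50 h, the run ends at 2.5 h
- amber: D 0.091 M; time 2.5 h; a closed flask charged with all of it at once and left for 2.5 h
- green: D 0.091 M; time 2.5 h; plug flow through a tube for 2.5 h, no back-mixing
- grey: D 0.091 M; one stirred flow tank at steady state, fed with the mixture as stated, mean residence time 2.5 h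

1. the set-up with the highest amount of Z at the outlet or at the end, in percent of the D put in ("none" if the first two lie within 2 percentage points) (violet / amber / green / grey / none)
2. amount of Z at the outlet or at the end, in percent of the D put in, violet
3. amount of Z at the outlet or at the end, in percent of the D put in, amber
4. amount of Z at the outlet or at the end, in percent of the D put in, green
5. amount of Z at the outlet or at the end, in percent of the D put in, grey

D was charged in the smaller amount, so it is the limiting reagent. In closed amber each D spent takes one X, so c_X − c_D stays at 0.0180 M, and ln(c_X/c_D) climbs from its start at the rate k3 times that gap. Green, without back-mixing, runs as amber does.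

Z is lost by step 1, so I carried its memory time τ = 1/k1, here 0.852 h: Z made a time a before the reading survives as exp(−a/τ). D's half-life by step 3 alone, with X as charged in amber, 0.21 h, is shorter than τ. I cut amber into slices and gave each its middle age.

| Slice | c_D at its end | D spent | Age | Z surviving |
|---|---|---|---|---|
| to 0.500 h | 0.0318 M | 65.1 % | 2.25 h | 4.64 % |
| to 1.25 h | 0.0134 M | 20.2 % | 1.62 h | 3.00 % |
| to 2.5 h | 0.00503 M | 9.21 % | 0.625 h | 4.42 % |

Read down the spent column of amber, the first slice is the largest. Read down the last column, the picture changes: by my reckoning the last slice of amber spent the least, yet left about as much Z. My sum was 12.1 % for amber and green, 0.90 percentage points above the forecast. I made no table for violet or grey.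

The forecast named violet, with 25.5 % for violet, 11.2 % for amber, 11.2 % for green and 19.1 % for grey, holding that “the set-up that forms Z latest keeps the most”.

The simulation gave 25.5 % for violet, 11.3 % for amber, 11.3 % for green and 19.1 % for grey, so violet led grey by 6.4 points, more than the margin. In violet 24.5 % of the D still stood as D at the end. If the rest of that D became Z evenly over 2.50 h, τ lets a share τ/tf·(1 − exp(−tf/τ)) survive, an estimate of 24.4 % for violet.

Green read at 1.0 h takes the same balance and τ in two slices, cut at 0.500 h, and I got 39.0 %. The simulation gave 36.7 %.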